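**Retrosynthetic overview**
1. Target 8 ⇐ methyl ether 6 by O-demethylation; the methyl group is the only protecting group and comes in with guaiacol.
2. 6 ⇐ phenol 4 + 2,4-dibromo-1-iodobenzene 5 by forming the diaryl ether C–O bond (key step: a proposed C–I-selective, gold-catalysed O-arylation).
3. 4 ⇐ guaiacol 1 by a directed tribromination that leaves the free OH next to Br and the OMe next to H, which is the oxygen pattern the target needs.
4. No ring is formed (both benzene rings are bought) and no stereocentre is set.

Assumption: the target has no stereocentre and no configurationally stable axis, so "single enantiomer" is taken to mean the achiral compound exactly as drawn.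

**Route**

Step 1
Reactants: 1 guaiacol (2-methoxyphenol)
Product: 4 2,3,4-tribromo-6-methoxyphenol (4,5,6-tribromoguaiacol), via 4-bromo-2-methoxyphenol 2 (not isolated), via 2,4-dibromo-6-methoxyphenol 3 (not isolated)
Conditions: Br2 (3.1 equiv), AcOH, 15 °C then 50 °C
Reagents that add atoms: bromine, BrBr
Why: Electrophilic aromatic bromination (SEAr) in which the free OH sends the first two bromines to its para and ortho positions and the third enters para to OMe (between the two bromines) rather than the OMe-flanked ortho site, so the OH ends up next to Br and the OMe next to H; no stereocentre.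

Step 2
Reactants: 4 2,3,4-tribromo-6-methoxyphenol (1.2 equiv); 5 2,4-dibromo-1-iodobenzene
Product: 6 1,2,3-tribromo-4-(2,4-dibromophenoxy)-5-methoxybenzene
Conditions: (MeDalphos)AuCl (5 mol %), AgOTf (1.1 equiv), K3PO4 (1.5 equiv), 4 Å MS, 1,2-dichlorobenzene, 80 °C, dark
Reagents that add atoms: none
Why: Proposed new method: Au(I)/Au(III) O-arylation of a fully ortho/para-blocked polybromophenol with an aryl iodide, in which the cationic (P,N)gold(I) adds oxidatively to the C–I bond of 5 only (C–Br bonds are inert to gold(I), unlike with Pd or Cu), Ag+ removes iodide, the phenoxide of 4 binds the aryl–Au(III) centre through oxygen because its ortho and para carbons carry OMe and Br and cannot be C-arylated, and C(sp2)–O reductive elimination releases the diaryl ether and Au(I); the closest known reaction type is the MeDalphos–gold C–N and C–O cross-coupling of aryl iodides with amines, aliphatic alcohols and carboxylates (an Ullmann-type etherification in outcome); no stereocentre.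

Step 3
Reactants: 6 1,2,3-tribromo-4-(2,4-dibromophenoxy)-5-methoxybenzene
Product: 8 3,4,5-tribromo-2-(2,4-dibromophenoxy)phenol, via aryloxydibromoborane 7 (not isolated)
Conditions: BBr3 (2 equiv), CH2Cl2, −78 °C to rt; then H2O, 0 °C
Reagents that add atoms: boron tribromide, BrB(Br)Br
Why: Lewis-acid aryl methyl ether cleavage (BBr3 demethylation) in which boron binds the methoxy oxygen, bromide attacks the methyl group (SN2) to give MeBr and borane 7, and water hydrolyses the B–O bond of 7 to the phenol, while the diaryl ether and the five C–Br bonds are inert to BBr3 at these temperatures; no stereocentre.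

**Compound list**
1 | guaiacol (2-methoxyphenol) | COc1ccccc1O | starting material
2 | 4-bromo-2-methoxyphenol (formed in the flask, not isolated) | COc1cc(Br)ccc1O | intermediate
3 | 2,4-dibromo-6-methoxyphenol (formed in the flask, not isolated) | COc1cc(Br)cc(Br)c1O | intermediate
4 | 2,3,4-tribromo-6-methoxyphenol (4,5,6-tribromoguaiacol) | COc1cc(Br)c(Br)c(Br)c1O | intermediate
5 | 2,4-dibromo-1-iodobenzene | Ic1ccc(Br)cc1Br | starting material
6 | 1,2,3-tribromo-4-(2,4-dibromophenoxy)-5-methoxybenzene | COc1cc(Br)c(Br)c(Br)c1Oc1ccc(Br)cc1Br | intermediate
7 | dibromo[3,4,5-tribromo-2-(2,4-dibromophenoxy)phenoxy]borane (formed in the flask, not isolated) | BrB(Br)Oc1cc(Br)c(Br)c(Br)c1Oc1ccc(Br)cc1Br | intermediate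
8 | 3,4,5-tribromo-2-(2,4-dibromophenoxy)phenol | Oc1cc(Br)c(Br)c(Br)c1Oc1ccc(Br)cc1Br | target

**Step count**
Total steps: 3. Longest linear sequence: 3 (1 → 4 → 6 → 8); 5 is purchased.

**Steps most likely to fail, with fallbacks**

Step 2 (the proposed gold-catalysed O-arylation) is the most likely to fail. Oxidative addition of the electron-poor, ortho-substituted iodide 5 to gold(I) may be slow. The hindered, weakly basic aryloxide may bind or eliminate poorly, and protodeauration to 1,3-dibromobenzene may compete. The fallback uses known metal-free diaryliodonium chemistry; it sets out from 5 (with 4 unchanged as the partner) and comes back to the route at 6. Compound 5 is oxidised with mCPBA and TsOH·H2O in MeCN at 55 °C to 2,4-dibromo-1-[hydroxy(tosyloxy)iodo]benzene F1. This is trapped in the same pot with 1,3,5-trimethoxybenzene to give (2,4-dibromophenyl)(2,4,6-trimethoxyphenyl)iodonium 4-methylbenzenesulfonate F2, which is precipitated with Et2O. F2 then arylates the potassium phenoxide of 4 (t-BuOK, THF, 40 °C) by ligand coupling at iodine(III). The electron-poor, ortho-substituted dibromophenyl group is transferred and the trimethoxyphenyl group leaves as its iodide, giving 6. This costs one extra step.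

Step 1 (tribromination) is the second risk. The third bromination may stall, may give some of the OMe-ortho isomer, or may run on to tetrabromoguaiacol that is hard to remove. The fallback fixes the order of bromination; it sets out from 1 and comes back at 4. Compound 1 is acetylated (Ac2O, pyridine) to 2-methoxyphenyl acetate F3. With the phenol masked, NBS in MeCN brominates para to OMe to give 5-bromo-2-methoxyphenyl acetate F4. Hydrolysis (NaOH, MeOH/H2O, then HCl) gives 5-bromo-2-methoxyphenol F5, which is also commercially available. Br2 (2.1 equiv) in AcOH then fills the only positions ortho and para to the free OH and gives 4.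

Step 3 (demethylation) is the third risk. The methoxy oxygen is flanked by the bulky aryloxy group and is weakly basic, so boron coordination and cleavage may be incomplete. The fallback drops Lewis-acid activation for a nucleophilic dealkylation; it sets out from 6 and comes back at 8 and makes no new compound (F0). Compound 6 is heated with LiCl (5 equiv) in DMF at 140 °C and then acidified with dilute HCl. Chloride attacks the methyl carbon (SN2), which is feasible because the leaving polybrominated aryloxyphenoxide is well stabilised.

**Further compounds**
F1 | step 2 | 2,4-dibromo-1-[hydroxy(tosyloxy)iodo]benzene | OI(OS(=O)(=O)c1ccc(C)cc1)c1ccc(Br)cc1Br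
F2 | step 2 | (2,4-dibromophenyl)(2,4,6-trimethoxyphenyl)iodonium 4-methylbenzenesulfonate | COc1cc(OC)c([I+]c2ccc(Br)cc2Br)c(OC)c1.Cc1ccc(cc1)S(=O)(=O)[O-]
F3 | step 1 | 2-methoxyphenyl acetate | COc1ccccc1OC(C)=O
F4 | step 1 | 5-bromo-2-methoxyphenyl acetate | COc1ccc(Br)cc1OC(C)=O
F5 | step 1 | 5-bromo-2-methoxyphenol | COc1ccc(Br)cc1O
F0 | step 3 | none | none
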